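**Retrosynthetic overview**
1. Target 14 ⇐ bis(benzyl ether) 13 by hydrogenolysis. The γ-lactone is the only ring made (step 5); the arene and auxiliary rings are bought.
2. 13 ⇐ acyclic imide/ester 10. The imide C=O becomes the lactone CH2–O, the benzyl ester C=O becomes the lactone C=O, and C3 is equilibrated to trans after ring closure.
3. 10 ⇐ the C3–C4 bond (lignan C8–C8') between the α-carbons of two 3-arylpropanoyl units, both normally donors. It is made by oxidative heterocoupling of two lithium enolates, one of which Fe(acac)3 turns into an α-carbonyl radical (enolonium equivalent); the (S)-oxazolidinone sets C4.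
4. Imide 7 and ester 2 ⇐ dihydroisoferulic acid 3, dihydroferulic acid 1, benzyl bromide and auxiliary 5.

Assumption: acids 1 and 3 are bought as catalogue compounds; compound numbers follow the forward route.

**Route**

Step 1
Reactants: 1 3-(4-hydroxy-3-methoxyphenyl)propanoic acid (dihydroferulic acid)
Product: 2 benzyl 3-[4-(benzyloxy)-3-methoxyphenyl]propanoate
Conditions: BnBr (2.3 equiv), K2CO3 (3 equiv), DMF, 60 °C
Reagents that add atoms: benzyl bromide, BrCc1ccccc1
Why: Williamson ether synthesis and carboxylate O-alkylation (two SN2 reactions on a benzylic bromide) protect the phenol and form the ester in one operation; no stereocenter is involved.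

Step 2
Reactants: 3 3-(3-hydroxy-4-methoxyphenyl)propanoic acid (dihydroisoferulic acid)
Product: 4 3-[3-(benzyloxy)-4-methoxyphenyl]propanoic acid
Conditions: BnBr (1.3 equiv), KOH (3 equiv), EtOH/H2O, reflux; then aq HCl to pH 2
Reagents that add atoms: benzyl bromide, BrCc1ccccc1
Why: Williamson ether synthesis on the phenoxide/carboxylate dianion, where the phenoxide is the better nucleophile and any benzyl ester formed is saponified in situ by the excess hydroxide.

Step 3
Reactants: 4 3-[3-(benzyloxy)-4-methoxyphenyl]propanoic acid; 5 (4S)-4-benzyl-1,3-oxazolidin-2-one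
Product: 7 (4S)-4-benzyl-3-{3-[3-(benzyloxy)-4-methoxyphenyl]propanoyl}-1,3-oxazolidin-2-one, via mixed pivalic anhydride 6 (not isolated)
Conditions: PivCl, Et3N, THF, −20 °C; then LiCl, 5, −20 °C → rt
Reagents that add atoms: none
Why: N-acylation of the oxazolidinone by a mixed anhydride (LiCl/Et3N activation), which is attacked only at the unhindered acyl carbonyl; the auxiliary stereocenter is bought in.

Step 4
Reactants: 7 (4S)-4-benzyl-3-{3-[3-(benzyloxy)-4-methoxyphenyl]propanoyl}-1,3-oxazolidin-2-one; 2 benzyl 3-[4-(benzyloxy)-3-methoxyphenyl]propanoate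
Product: 10 benzyl (2RS,3R)-2-[4-(benzyloxy)-3-methoxybenzyl]-3-[3-(benzyloxy)-4-methoxybenzyl]-4-[(4S)-4-benzyl-2-oxo-1,3-oxazolidin-3-yl]-4-oxobutanoate (C2-epimer mixture), via imide lithium enolate 8 (not isolated), via ester lithium enolate 9 (not isolated)
Conditions: 7 (1.0 equiv), 2 (1.2 equiv), LiN(iPr)2 (LDA, commercial solution, 2.3 equiv), THF, −78 °C, 30 min; Fe(acac)3 (Fe(C5H7O2)3, 2.2 equiv), −78 °C → rt; 1 M HCl
Reagents that add atoms: none
Why: Oxidative enolate heterocoupling, in which trivalent iron oxidises one lithium enolate by one electron to an electrophilic α-carbonyl radical (enolonium equivalent) that the second, electronically different enolate captures before a second oxidation gives the 1,4-dicarbonyl; the 4-benzyl group of chelated Z-enolate 8 shields one face, so the bond forms anti to it as in an Evans alkylation and fixes C3 as R, while C2 forms as an epimer mixture that step 5 corrects.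

Step 5
Reactants: 10 benzyl (2RS,3R)-2-[4-(benzyloxy)-3-methoxybenzyl]-3-[3-(benzyloxy)-4-methoxybenzyl]-4-[(4S)-4-benzyl-2-oxo-1,3-oxazolidin-3-yl]-4-oxobutanoate
Product: 13 (3R,4R)-3-[4-(benzyloxy)-3-methoxybenzyl]-4-[3-(benzyloxy)-4-methoxybenzyl]dihydrofuran-2(3H)-one, via hydroxy ester 11 (not isolated), via lactone epimer mixture 12 (not isolated)
Conditions: NaBH4 (4 equiv), THF/H2O 4:1, 0 °C → rt; extractive work-up, crude in PhMe, DBU (2 equiv), 80 °C
Reagents that add atoms: none
Why: Chemoselective reductive cleavage of the N-acyloxazolidinone by NaBH4 in wet THF gives the primary alcohol and spares the benzyl ester, then DBU drives 5-exo-trig lactonisation (loss of BnOH) and base-mediated epimerisation of the enolisable C3 to the thermodynamically favoured trans (3R) lactone, C4 no longer being epimerisable.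

Step 6
Reactants: 13 (3R,4R)-3-[4-(benzyloxy)-3-methoxybenzyl]-4-[3-(benzyloxy)-4-methoxybenzyl]dihydrofuran-2(3H)-one
Product: 14 (3R,4R)-3-(4-hydroxy-3-methoxybenzyl)-4-(3-hydroxy-4-methoxybenzyl)dihydrofuran-2(3H)-one (target)
Conditions: H2 (1 atm), 10% Pd/C, EtOAc/EtOH, rt
Reagents that add atoms: none
Why: Catalytic hydrogenolysis of the two aryl benzyl ethers under neutral conditions leaves the lactone, the methyl ethers and both stereocenters untouched.

**Compound list**
1 | 3-(4-hydroxy-3-methoxyphenyl)propanoic acid (dihydroferulic acid) | COc1cc(CCC(=O)O)ccc1O | starting material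
2 | benzyl 3-[4-(benzyloxy)-3-methoxyphenyl]propanoate | COc1cc(CCC(=O)OCc2ccccc2)ccc1OCc1ccccc1 | intermediate
3 | 3-(3-hydroxy-4-methoxyphenyl)propanoic acid (dihydroisoferulic acid) | COc1ccc(CCC(=O)O)cc1O | starting material
4 | 3-[3-(benzyloxy)-4-methoxyphenyl]propanoic acid | COc1ccc(CCC(=O)O)cc1OCc1ccccc1 | intermediate
5 | (4S)-4-benzyl-1,3-oxazolidin-2-one | O=C1N[C@@H](Cc2ccccc2)CO1 | starting material
6 | 3-[3-(benzyloxy)-4-methoxyphenyl]propanoic pivalic anhydride | COc1ccc(CCC(=O)OC(=O)C(C)(C)C)cc1OCc1ccccc1 | intermediate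
7 | (4S)-4-benzyl-3-{3-[3-(benzyloxy)-4-methoxyphenyl]propanoyl}-1,3-oxazolidin-2-one | COc1ccc(CCC(=O)N2C(=O)OC[C@@H]2Cc2ccccc2)cc1OCc1ccccc1 | intermediate
8 | lithium (Z)-enolate of 7 (OLi cis to the CH2Ar group) | [Li]O/C(=C\Cc1ccc(OC)c(OCc2ccccc2)c1)N1C(=O)OC[C@@H]1Cc1ccccc1 | intermediate
9 | lithium enolate of 2 (OLi trans to the CH2Ar group) | [Li]O/C(OCc1ccccc1)=C/Cc1ccc(OCc2ccccc2)c(OC)c1 | intermediate
10 | benzyl (2RS,3R)-2-[4-(benzyloxy)-3-methoxybenzyl]-3-[3-(benzyloxy)-4-methoxybenzyl]-4-[(4S)-4-benzyl-2-oxo-1,3-oxazolidin-3-yl]-4-oxobutanoate (C2 epimers, C3 fixed R) | O=C(N1C(=O)OC[C@@H]1Cc1ccccc1)[C@H](Cc1ccc(OC)c(OCc2ccccc2)c1)C(Cc1ccc(OCc2ccccc2)c(OC)c1)C(=O)OCc1ccccc1 | intermediate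
11 | benzyl (2RS,3R)-2-[4-(benzyloxy)-3-methoxybenzyl]-3-[3-(benzyloxy)-4-methoxybenzyl]-4-hydroxybutanoate | OC[C@H](Cc1ccc(OC)c(OCc2ccccc2)c1)C(Cc1ccc(OCc2ccccc2)c(OC)c1)C(=O)OCc1ccccc1 | intermediate
12 | (3RS,4R)-3-[4-(benzyloxy)-3-methoxybenzyl]-4-[3-(benzyloxy)-4-methoxybenzyl]dihydrofuran-2(3H)-one (cis/trans mixture) | COc1ccc(C[C@H]2COC(=O)C2Cc2ccc(OCc3ccccc3)c(OC)c2)cc1OCc1ccccc1 | intermediate
13 | (3R,4R)-3-[4-(benzyloxy)-3-methoxybenzyl]-4-[3-(benzyloxy)-4-methoxybenzyl]dihydrofuran-2(3H)-one (trans) | COc1ccc(C[C@H]2COC(=O)[C@@H]2Cc2ccc(OCc3ccccc3)c(OC)c2)cc1OCc1ccccc1 | intermediate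
14 | (3R,4R)-3-(4-hydroxy-3-methoxybenzyl)-4-(3-hydroxy-4-methoxybenzyl)dihydrofuran-2(3H)-one | COc1ccc(C[C@H]2COC(=O)[C@@H]2Cc2ccc(O)c(OC)c2)cc1O | target

**Count and risks**
Total steps: 6. Longest linear sequence: 5 steps (3 → 4 → 7 → 10 → 13 → 14); step 5 is counted as one step although an extractive work-up separates its two stages.

Most likely to fail:

- **Step 4 (oxidative heterocoupling).** Homodimers of either enolate, a low yield or imperfect facial control at C3 are the main risks. The fallback sets out from 7 and returns at 13, making the same C3–C4 bond by polar alkylation. The sodium enolate of 7 (NaN(SiMe3)2, THF, −78 °C) is alkylated with tert-butyl bromoacetate to give tert-butyl (3R)-3-[3-(benzyloxy)-4-methoxybenzyl]-4-[(4S)-4-benzyl-2-oxo-1,3-oxazolidin-3-yl]-4-oxobutanoate F1. LiBH4/MeOH in THF at 0 °C gives tert-butyl (3R)-3-[3-(benzyloxy)-4-methoxybenzyl]-4-hydroxybutanoate F2, which TsOH in PhMe closes to (4R)-4-[3-(benzyloxy)-4-methoxybenzyl]dihydrofuran-2(3H)-one F3. The lithium enolate of F3 (LiN(SiMe3)2, THF, −78 °C) is then benzylated anti to the C4 substituent with 4-(benzyloxy)-3-methoxybenzyl bromide F4 (from commercial 4-(benzyloxy)-3-methoxybenzyl alcohol and PBr3), giving trans lactone 13 directly.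

- **Step 5 (imide reduction, lactonisation, epimerisation).** The hindered imide may be attacked at the ring carbonyl, or the ester/lactone may be over-reduced. The fallback sets out from 10 and returns at 11. LiOH/H2O2 in THF/H2O at 0 °C removes the auxiliary hydrolytically to give (2R,3RS)-4-(benzyloxy)-2-[3-(benzyloxy)-4-methoxybenzyl]-3-[4-(benzyloxy)-3-methoxybenzyl]-4-oxobutanoic acid F5. BH3·SMe2 in THF reduces the free acid in the presence of the benzyl ester to hydroxy ester 11, which re-enters at the DBU stage.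

- **Step 2 (phenol-selective benzylation of a free acid).** Incomplete O-alkylation or persistent ester can lower the yield. The fallback sets out from 3 and returns at 4. Exhaustive benzylation (BnBr, K2CO3, DMF) gives benzyl 3-[3-(benzyloxy)-4-methoxyphenyl]propanoate F6, and LiOH in THF/H2O saponifies only the ester to give 4.

**Further compounds**
F1 | step 4 | tert-butyl (3R)-3-[3-(benzyloxy)-4-methoxybenzyl]-4-[(4S)-4-benzyl-2-oxo-1,3-oxazolidin-3-yl]-4-oxobutanoate | O=C(N1C(=O)OC[C@@H]1Cc1ccccc1)[C@H](Cc1ccc(OC)c(OCc2ccccc2)c1)CC(=O)OC(C)(C)C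
F2 | step 4 | tert-butyl (3R)-3-[3-(benzyloxy)-4-methoxybenzyl]-4-hydroxybutanoate | OC[C@H](Cc1ccc(OC)c(OCc2ccccc2)c1)CC(=O)OC(C)(C)C
F3 | step 4 | (4R)-4-[3-(benzyloxy)-4-methoxybenzyl]dihydrofuran-2(3H)-one | COc1ccc(C[C@H]2COC(=O)C2)cc1OCc1ccccc1
F4 | step 4 | 4-(benzyloxy)-3-methoxybenzyl bromide | COc1cc(CBr)ccc1OCc1ccccc1
F5 | step 5 | (2R,3RS)-4-(benzyloxy)-2-[3-(benzyloxy)-4-methoxybenzyl]-3-[4-(benzyloxy)-3-methoxybenzyl]-4-oxobutanoic acid | OC(=O)[C@H](Cc1ccc(OC)c(OCc2ccccc2)c1)C(Cc1ccc(OCc2ccccc2)c(OC)c1)C(=O)OCc1ccccc1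
F6 | step 2 | benzyl 3-[3-(benzyloxy)-4-methoxyphenyl]propanoate | COc1ccc(CCC(=O)OCc2ccccc2)cc1OCc1ccccc1
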